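## Retrosynthetic overview
1. C4'–OH and C5'–H come from conjugate hydration (borylation, then oxidation) of the strained α-alkylidene γ-lactone in the anhydro cage compound.
2. Ring C and the bicyclo[2.2.2]octane form together in an intramolecular Diels–Alder reaction. A butenolide-fused 6-alkyl-6-methylcyclohexa-2,4-dienone adds to the C8=C12 exocyclic alkene (bonds C8–C6' and C12–C3').
3. The dienone comes from a Michael union (C11–C1') of a pinane α-methylene ketone with a keto-butenolide, followed by C8 methylenation and C3'–C4' dehydrogenation.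
4. Ring A forms by acid fragmentation of the pinane cyclobutane, with the C4 cation caught by the cis (Z)-enoic acid. C5 is bought in (−)-myrtenal and C10 is set by its deconjugative methylation.
5. The keto-butenolide comes from a Diels–Alder reaction of a 2-silyloxydiene with methyl 4-hydroxybut-2-ynoate. Ring order: B (bought), then polyketide ring plus butenolide, then A, then C plus cage.

Atom labels (target):
- ring A = O–C3(=O)–C2=C1–C10–C5–C4(Me)2
- ring B = C5–C6–C7–C8–C9–C10
- C11 = CH2 between C9 and C1'; C12 = CH2 between C8 and C3'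
- cage = C1'(Me)–C2'(=O)–C3'(Me)–C4'(OH)–C5'(H)–C6'
- γ-lactone = C6'–C7'H2–O–C8'(=O)–C5'

Assumption: tert-butyl bis(2,2,2-trifluoroethyl)phosphonoacetate, methyl 4-hydroxybut-2-ynoate and 2-methylpent-1-en-3-one are bought as catalogue chemicals.

## Route

Step 1
Reactants: 1 (1R,5S)-(−)-myrtenal
Product: 2 2,6,6-trimethylbicyclo[3.1.1]hept-3-ene-2-carbaldehyde (bridgeheads as in 1; 2-methyl anti and 2-formyl syn to the CMe2 bridge)
Conditions: KOtBu, MeI, THF, −78 → 0 °C
Reagents that add atoms: iodomethane, CI
Why: Deconjugative α-alkylation: γ-deprotonation gives the extended dienolate, which is methylated at its α-carbon (C10) from the face away from the CMe2 bridge, so the methyl ends anti and the formyl group syn to that bridge.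

Step 2
Reactants: 2 α-methylated aldehyde
Product: 3 tert-butyl (Z)-3-(2,6,6-trimethylbicyclo[3.1.1]hept-3-en-2-yl)prop-2-enoate (side chain syn to the CMe2 bridge)
Conditions: (CF3CH2O)2P(O)CH2CO2tBu, KN(SiMe3)2, 18-crown-6, THF, −78 °C
Reagents that add atoms: tert-butyl bis(2,2,2-trifluoroethyl)phosphonoacetate, CC(C)(C)OC(=O)CP(=O)(OCC(F)(F)F)OCC(F)(F)F
Why: The Still–Gennari variant of the Horner–Wadsworth–Emmons olefination gives under kinetic control the (Z)-enoate that a seven-membered lactone needs, and it touches no stereocentre.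

Step 3
Reactants: 3 (Z)-enoate alkene
Product: 5 tert-butyl (Z)-3-(2,6,6-trimethyl-4-oxobicyclo[3.1.1]heptan-2-yl)prop-2-enoate (C8 ketone), via alkylborane 4 (not isolated)
Conditions: BH3·SMe2, THF, 0 °C; then N-methylmorpholine N-oxide, nPr4N[RuO4] (5 mol%), 4 Å MS, CH2Cl2, rt
Reagents that add atoms: borane–dimethyl sulfide, B.CSC (boron of 4); N-methylmorpholine N-oxide, C[N+]1([O-])CCOCC1 (ketone oxygen)
Why: Brown hydroboration puts boron on C8, the alkene carbon remote from quaternary C10, anti to the CMe2 bridge, and much faster than it attacks the electron-poor enoate; in-flask Ley–Griffith oxidation then carries C–B through to the ketone and erases the transient centre.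

Step 4
Reactants: 5 C8 ketone
Product: 8 tert-butyl (Z)-3-(2,6,6-trimethyl-3-methylidene-4-oxobicyclo[3.1.1]heptan-2-yl)prop-2-enoate (α-methylene ketone), via Mannich base 6 (not isolated), via methiodide 7 (not isolated)
Conditions: LiN(iPr)2, THF, −78 °C; [CH2=NMe2]I, −78 °C → rt; MeI, Et2O, rt; aq. NaHCO3, CH2Cl2, rt
Reagents that add atoms: dimethyl(methylidene)ammonium iodide, C=[N+](C)C.[I-]; iodomethane, CI (N-methyl of 7 only)
Why: Eschenmoser methylenation (Mannich reaction, then Hofmann-type elimination) is regiospecific because the ketone can enolise only towards C9, C7 being a bridgehead.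

Step 5
Reactants: 9 2-methylpent-1-en-3-one
Product: 10 (Z)-3-(tert-butyldimethylsilyloxy)-2-methylpenta-1,3-diene
Conditions: TBSOTf, Et3N, CH2Cl2, 0 °C
Reagents that add atoms: tert-butyldimethylsilyl triflate, CC(C)(C)[Si](C)(C)OS(=O)(=O)C(F)(F)F
Why: Soft enolisation and O-silylation on the ethyl side gives the (Z)-2-silyloxydiene, whose terminal methyl points outward in the reactive s-cis form.

Step 6
Reactants: 10 silyloxydiene; 11 methyl 4-hydroxybut-2-ynoate
Product: 13 4,6-dimethyl-6,7-dihydro-2-benzofuran-1,5(3H,4H)-dione (keto-butenolide; C1' and C3' labile or erased later so used as the mixture), via cyclohexadiene adduct 12 (not isolated)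
Conditions: toluene (degassed), 110 °C; then 1 M HCl, THF, rt
Reagents that add atoms: none
Why: In this Diels–Alder cycloaddition the nucleophilic enol-ether terminus (C1') bonds to the β-carbon of the ynoate (C6', the "para" orientation), and acid then removes the silyl group and closes the butenolide from the cis CH2OH/CO2Me pair.

Step 7
Reactants: 8 α-methylene ketone; 13 keto-butenolide
Product: 14 Michael adduct with the C11–C1' bond and quaternary C1' (configuration as in the target; C9 and C3' are epimer mixtures)
Conditions: LiOtBu (20 mol%), THF–toluene (degassed), −40 → −20 °C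
Reagents that add atoms: none
Why: Kinetic Michael addition: only C1'–H is both α to the ketone and vinylogous to the lactone, and its lithium enolate stacks on the s-cis enone face anti to the CMe2 bridge, with Li bridging the two carbonyl oxygens and the bicyclic body turned away from ring B, which fixes C1'.

Step 8
Reactants: 14 Michael adduct
Product: 16 ring A/B keto-lactone (cis-fused ε-lactone; H5 and H9 and 10-Me on one face; C4 and C1 and C11 on the other; C3' mixture), via free enoic acid 15 (not isolated)
Conditions: TfOH (2.5 equiv), CH2Cl2, −20 → 23 °C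
Reagents that add atoms: none
Why: Acid cleaves the tert-butyl ester and triggers the nopinone-type cyclobutane fragmentation (C7–C4 scission of the protonated ketone); the tertiary C4 cation is trapped by the cis (Z)-enoic acid as the seven-membered lactone, while C9 equilibrates through the enol to the equatorial C11 epimer.

Step 9
Reactants: 16 keto-lactone
Product: 17 C8 exocyclic methylene compound (C8=C12H2; other centres unchanged)
Conditions: Zn, CH2Br2, TiCl4, THF–CH2Cl2, 0 °C → rt
Reagents that add atoms: dibromomethane, BrCBr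
Why: The non-basic Oshima–Lombardo methylenation attacks only the accessible ring B ketone and not the C2' ketone flanked by C1' and C3' or the lactones, and it avoids both C9 epimerisation and retro-Michael cleavage.

Step 10
Reactants: 17 methylene ketone
Product: 18 cyclohexa-2,4-dienone (C3'=C4' and C5'=C6'; C1' quaternary)
Conditions: IBX, DMSO–fluorobenzene, 70 °C
Reagents that add atoms: none
Why: IBX dehydrogenation of the ketone can proceed only through the C2'=C3' enol and removes the doubly allylic C4'–H; quaternary C1' stops the oxidation at the dienone, and the C3' mixture converges.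

Step 11
Reactants: 18 dienone
Product: 19 anhydro cage compound (ring C and bicyclo[2.2.2]octene closed; C4'=C5' conjugated to the γ-lactone)
Conditions: o-dichlorobenzene, BHT, 160 °C, sealed tube
Reagents that add atoms: none
Why: Intramolecular Diels–Alder reaction of the electron-poor dienone with the 1,1-dialkyl alkene: the short C11–C9 tether on C1' allows addition only to the diene face bearing C11 and to the axial alkene face cis to C11, so C8, C6' and C3' follow from C1' and C9 and ring C is cis-fused.

Step 12
Reactants: 19 anhydro cage compound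
Product: 21 target CNP0295808.3, via pinacol boronate 20 (not isolated)
Conditions: B2pin2 (1.05 equiv), CuCl (5 mol%), Xantphos (5 mol%), NaOtBu (10 mol%), MeOH (2 equiv), THF, rt; then NaBO3·4H2O, THF–H2O, rt
Reagents that add atoms: bis(pinacolato)diboron, CC1(C)OB(OC1(C)C)B1OC(C)(C)C(C)(C)O1 (boron of 20); sodium perborate, [Na+].[O-]OB=O (hydroxyl oxygen)
Why: Copper-catalysed conjugate borylation should prefer the strained s-cis α-alkylidene γ-lactone over the twisted, doubly shielded ring A enoate; boron enters C4' from the face syn to the flat C2' carbonyl bridge, the enolate is protonated at C5' anti to the boronate, and oxidation retains configuration.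

## Compound list
1 | (1R,5S)-(−)-myrtenal | CC1(C)[C@H]2CC=C(C=O)[C@@H]1C2 | starting material
2 | 2,6,6-trimethylbicyclo[3.1.1]hept-3-ene-2-carbaldehyde (Me anti, CHO syn to CMe2 bridge) | CC1(C)[C@H]2C=C[C@@](C)(C=O)[C@@H]1C2 | intermediate
3 | tert-butyl (Z)-enoate of 2 | CC1(C)[C@H]2C=C[C@@](C)(/C=C\C(=O)OC(C)(C)C)[C@@H]1C2 | intermediate
4 | C8 alkylborane (boron anti to CMe2 bridge) | CC1(C)[C@H]2[C@H](B)C[C@@](C)(/C=C\C(=O)OC(C)(C)C)[C@@H]1C2 | intermediate
5 | C8 ketone | CC1(C)[C@H]2C(=O)C[C@@](C)(/C=C\C(=O)OC(C)(C)C)[C@@H]1C2 | intermediate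
6 | C9 dimethylaminomethyl ketone (Mannich base) | CC1(C)[C@H]2C(=O)[C@H](CN(C)C)[C@@](C)(/C=C\C(=O)OC(C)(C)C)[C@@H]1C2 | intermediate
7 | methiodide of 6 | CC1(C)[C@H]2C(=O)[C@H](C[N+](C)(C)C)[C@@](C)(/C=C\C(=O)OC(C)(C)C)[C@@H]1C2.[I-] | intermediate
8 | α-methylene ketone | CC1(C)[C@H]2C(=O)C(=C)[C@@](C)(/C=C\C(=O)OC(C)(C)C)[C@@H]1C2 | intermediate
9 | 2-methylpent-1-en-3-one | CCC(=O)C(C)=C | starting material
10 | (Z)-3-(tert-butyldimethylsilyloxy)-2-methylpenta-1,3-diene | C/C=C(\O[Si](C)(C)C(C)(C)C)C(C)=C | intermediate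
11 | methyl 4-hydroxybut-2-ynoate | OCC#CC(=O)OC | starting material
12 | Diels–Alder adduct (1,4-cyclohexadiene silyl enol ether) | CC1C(CO)=C(C(=O)OC)CC(C)=C1O[Si](C)(C)C(C)(C)C | intermediate
13 | 4,6-dimethyl-6,7-dihydro-2-benzofuran-1,5(3H,4H)-dione | CC1CC2=C(COC2=O)C(C)C1=O | intermediate
14 | Michael adduct (C1' set; C9, C3' mixtures) | CC1(C)[C@H]2C(=O)C(C[C@@]3(C)C(=O)C(C)CC4=C3COC4=O)[C@@](C)(/C=C\C(=O)OC(C)(C)C)[C@@H]1C2 | intermediate
15 | free (Z)-enoic acid of 14 | CC1(C)[C@H]2C(=O)C(C[C@@]3(C)C(=O)C(C)CC4=C3COC4=O)[C@@](C)(/C=C\C(=O)O)[C@@H]1C2 | intermediate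
16 | ring A/B keto-lactone | CC1(C)OC(=O)C=C[C@@]2(C)[C@@H]1CCC(=O)[C@H]2C[C@@]3(C)C(=O)C(C)CC4=C3COC4=O | intermediate
17 | C8 exocyclic methylene compound | CC1(C)OC(=O)C=C[C@@]2(C)[C@@H]1CCC(=C)[C@H]2C[C@@]3(C)C(=O)C(C)CC4=C3COC4=O | intermediate
18 | cyclohexa-2,4-dienone | CC1(C)OC(=O)C=C[C@@]2(C)[C@@H]1CCC(=C)[C@H]2C[C@@]3(C)C(=O)C(C)=CC4=C3COC4=O | intermediate
19 | anhydro cage compound | CC1(C)OC(=O)C=C[C@@]2(C)[C@@H]1CC[C@]13C[C@]4(C)C(=O)[C@](C)(C[C@@H]21)[C@]31COC(=O)C1=C4 | intermediate
20 | C4' pinacol boronate | CC1(C)OC(=O)C=C[C@@]2(C)[C@@H]1CC[C@]13C[C@]4(C)C(=O)[C@](C)(C[C@@H]21)[C@]31COC(=O)[C@H]1[C@H]4B1OC(C)(C)C(C)(C)O1 | intermediate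
21 | CNP0295808.3 | CC1(C)OC(=O)C=C[C@@]2(C)[C@@H]1CC[C@]13C[C@]4(C)C(=O)[C@](C)(C[C@@H]21)[C@]31COC(=O)[C@H]1[C@H]4O | target

## Step count and risks
Total steps: 12. Longest linear sequence: 10 steps (steps 1–4 and 7–12, from 1 to 21).

**Step 7 (site and facial selectivity at C1').** The enolate of 13 may react through C5' or oxygen, or the open transition state may give the wrong C1' epimer, which cannot close a cis-fused ring C.
- The fallback sets out from 13 (with 8) and comes back at 14.
- 13 is silylated (TMSCl, Et3N) to the trimethylsilyl dienol ether F1.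
- F1 is combined with 8, acting as a 1-oxadiene, in an inverse-electron-demand hetero-Diels–Alder reaction (Eu(fod)3 catalysis) to give the 2-silyloxy-dihydropyran adduct F2.
- This makes C11–C1' and O–C2' suprafacially on the enone face anti to the CMe2 bridge, which excludes C5' attack. Dilute acetic acid then hydrolyses F2 to 14.

**Step 11 (the cycloaddition joins three contiguous quaternary carbons against the polar bias of the dienone).** Retro-ene loss of the side chain with aromatisation may win at 160 °C.
- The fallback sets out from 18 and comes back at 19.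
- 1,2-Reduction of the dienone (NaBH4, CeCl3·7H2O, MeOH) gives the cyclohexadienol F3, which has no carbonyl for the aromatising retro-ene path and tolerates harsher heating.
- Its intramolecular Diels–Alder reaction gives the cage alcohol F4.
- Dess–Martin periodinane re-oxidises F4 to 19.

**Step 12 (chemoselectivity between the two enoates, and the C5' protonation).** The ring A enoate may be borylated as well.
- The fallback sets out from 19 and comes back at 21, and it relies on alkene nucleophilicity instead of electrophilicity.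
- Dimethyldioxirane epoxidises only the strained trisubstituted C4'=C5' alkene, from the face syn to the C2' carbonyl bridge, giving the α,β-epoxy lactone F5.
- SmI2 (THF–MeOH, −78 °C) cleaves the C5'–O bond, and the resulting enolate is protonated anti to the C4' alkoxide to give 21.

## Further compounds
F1 | step 7 | trimethylsilyl dienol ether of 13 | CC1CC2=C(COC2=O)C(C)=C1O[Si](C)(C)C
F2 | step 7 | 2-silyloxy-dihydropyran hetero-Diels–Alder adduct of 8 and F1 | CC1(C)[C@H]2C3=C(C[C@]4(C)C5=C(CC(C)C4(O3)O[Si](C)(C)C)C(=O)OC5)[C@@](C)(/C=C\C(=O)OC(C)(C)C)[C@@H]1C2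
F3 | step 11 | cyclohexadienol from 18 (C2' carbinol mixture) | CC1(C)OC(=O)C=C[C@@]2(C)[C@@H]1CCC(=C)[C@H]2C[C@@]3(C)C(O)C(C)=CC4=C3COC4=O
F4 | step 11 | cage alcohol (C2' carbinol mixture) | CC1(C)OC(=O)C=C[C@@]2(C)[C@@H]1CC[C@]13C[C@]4(C)C(O)[C@](C)(C[C@@H]21)[C@]31COC(=O)C1=C4
F5 | step 12 | C4',C5'-epoxy lactone (oxygen syn to the C2' bridge) | CC1(C)OC(=O)C=C[C@@]2(C)[C@@H]1CC[C@]13C[C@]4(C)C(=O)[C@](C)(C[C@@H]21)[C@]31COC(=O)[C@@]15O[C@@H]45
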